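**Plan**

- Cuts: after removal of the two silyl ethers, ring A is opened at C8–C8a and C4a–C5. This leaves a chiral 5-phenylsulfinyl-2,3-dihydropyran-4-one (ring C; its enol ether double bond is the future C4a=C8a) and a geranyl-bearing 1-methoxy-1,3-bis(silyloxy)diene. Ring C is cut at C2–C3 and O1–C8a, the diene at the geranyl CH2–C8 bond.
- Enabling feature: ring A is a phloroglucinol-type (1,3,5-trioxygenated) benzene whose oxygen on C8a is O1 of ring C, with C8 (geranyl) and C4a (carrying the C4 ketone) on either side of C8a. A (4+2) addition across C4a=C8a therefore fixes the 8-geranyl pattern by construction.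
- Forward order: diene from methyl acetoacetate and geranyl bromide; ring C by asymmetric hetero-Diels–Alder reaction, C3 hydroxylation and C4a sulfinylation; ring A closed last; desilylation.
- Activating group: C4a carries a phenylsulfinyl group rather than a halide. It polarises the alkene more strongly and sits cis to H8a in the cycloadduct, which is what a base-free thermal syn-elimination requires.
- Stereochemistry: C2 from the titanium–BINOL catalyst, C3 by hydroxylation trans to the C2 aryl group; neither centre is touched afterwards, and the 2E alkene comes from geranyl bromide.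

Key step: step 10

Assumption: the (S)-BINOL–titanium catalyst is taken to attack the aldehyde face that gives the (2S)-pyranone, by analogy with its usual facial preference; if the sense is opposite, (R)-BINOL is used. TBS = tert-butyldimethylsilyl.

**Route**

Step 1
Reactants: 1 methyl acetoacetate; 2 geranyl bromide
Product: 3 methyl (6E)-7,11-dimethyl-3-oxododeca-6,10-dienoate
Conditions: LiN(iPr)2 (2.2 equiv), THF, 0 °C; then 2, 0 → 23 °C; aq. NH4Cl
Reagents that add atoms: none
Why: γ-Alkylation of the acetoacetate dianion, whose terminal carbanion is the more nucleophilic site and displaces the allylic bromide by SN2 without affecting the 2E alkene.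

Step 2
Reactants: 3 methyl (6E)-7,11-dimethyl-3-oxododeca-6,10-dienoate
Product: 4 methyl (2Z,6E)-7,11-dimethyl-3-(trimethylsilyloxy)dodeca-2,6,10-trienoate
Conditions: Me3SiCl, Et3N, toluene, 23 °C
Reagents that add atoms: chlorotrimethylsilane C[Si](C)(C)Cl
Why: Soft enolisation and O-silylation of the β-ketoester gives the conjugated silyl enol ether, the standard first stage in making 1,3-bis(silyloxy)dienes.

Step 3
Reactants: 4 methyl (2Z,6E)-7,11-dimethyl-3-(trimethylsilyloxy)dodeca-2,6,10-trienoate
Product: 5 (1E,3Z,6E)-1-methoxy-7,11-dimethyl-1,3-bis(trimethylsilyloxy)dodeca-1,3,6,10-tetraene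
Conditions: LiN(iPr)2, THF, −78 °C; Me3SiCl, −78 → 0 °C; filtered and used crude
Reagents that add atoms: chlorotrimethylsilane C[Si](C)(C)Cl
Why: Kinetic γ-deprotonation of the unsaturated ester and O-silylation of the resulting dienolate (ester enolate silylation) is the established route to 4-substituted 1-methoxy-1,3-bis(silyloxy)dienes; the diene geometry has no consequence later.

Step 4
Reactants: 6 4-hydroxybenzaldehyde
Product: 7 4-(tert-butyldimethylsilyloxy)benzaldehyde
Conditions: t-BuMe2SiCl, imidazole, DMF, 23 °C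
Reagents that add atoms: tert-butyldimethylsilyl chloride CC(C)(C)[Si](C)(C)Cl
Why: Routine phenol silylation gives an ether that tolerates the amide bases, peracid and heat used later and is removed by fluoride at the end.

Step 5
Reactants: 7 4-(tert-butyldimethylsilyloxy)benzaldehyde; 8 (E)-1-methoxy-3-(trimethylsilyloxy)buta-1,3-diene
Product: 10 (2S)-2-[4-(tert-butyldimethylsilyloxy)phenyl]-2,3-dihydro-4H-pyran-4-one, via silyl aldol adduct 9 (not isolated)
Conditions: (S)-BINOL (20 mol %), Ti(OiPr)4 (10 mol %), 4 Å molecular sieves, Et2O, −20 °C; then CF3CO2H, CH2Cl2, 0 °C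
Reagents that add atoms: none
Why: Catalytic asymmetric hetero-Diels–Alder reaction in its Mukaiyama aldol/cyclisation form, in which the BINOL–titanium complex shields one face of the bound aldehyde and so sets C2, and acid then closes ring C with loss of methanol and the silyl group.

Step 6
Reactants: 10 (2S)-2-[4-(tert-butyldimethylsilyloxy)phenyl]-2,3-dihydro-4H-pyran-4-one
Product: 11 (2R,3R)-2-[4-(tert-butyldimethylsilyloxy)phenyl]-3-hydroxy-2,3-dihydro-4H-pyran-4-one
Conditions: NaN(SiMe3)2, THF, −78 °C; 2-(phenylsulfonyl)-3-phenyloxaziridine, −78 °C; aq. NH4Cl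
Reagents that add atoms: 2-(phenylsulfonyl)-3-phenyloxaziridine O=S(=O)(c1ccccc1)N2OC2c3ccccc3
Why: Enolate hydroxylation with an N-sulfonyloxaziridine: C3 is the only enolisable position and oxygen is delivered to the face anti to the neighbouring C2 aryl group, giving the 2,3-trans alcohol, which is also the more stable diequatorial isomer (the C2 descriptor changes from S to R by priority only).

Step 7
Reactants: 11 (2R,3R)-2-[4-(tert-butyldimethylsilyloxy)phenyl]-3-hydroxy-2,3-dihydro-4H-pyran-4-one
Product: 12 (2R,3R)-3-(tert-butyldimethylsilyloxy)-2-[4-(tert-butyldimethylsilyloxy)phenyl]-2,3-dihydro-4H-pyran-4-one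
Conditions: t-BuMe2SiOSO2CF3, 2,6-lutidine, CH2Cl2, −78 → 0 °C
Reagents that add atoms: tert-butyldimethylsilyl trifluoromethanesulfonate CC(C)(C)[Si](C)(C)OS(=O)(=O)C(F)(F)F
Why: Silylation of a hindered secondary alcohol with the silyl triflate and a hindered pyridine base is standard and does not epimerise the α-oxygenated ketone.

Step 8
Reactants: 12 (2R,3R)-3-(tert-butyldimethylsilyloxy)-2-[4-(tert-butyldimethylsilyloxy)phenyl]-2,3-dihydro-4H-pyran-4-one
Product: 13 (2R,3R)-3-(tert-butyldimethylsilyloxy)-2-[4-(tert-butyldimethylsilyloxy)phenyl]-5-(phenylthio)-2,3-dihydro-4H-pyran-4-one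
Conditions: PhSCl, CH2Cl2, −78 °C; then Et3N, −78 → 0 °C
Reagents that add atoms: benzenesulfenyl chloride ClSc1ccccc1
Why: Electrophilic α-sulfenylation of the vinylogous ester: C5 is the nucleophilic enol-ether carbon and loss of HCl restores the enone, the sulfur counterpart of the routine α-halogenation and α-selenenylation of such enones.

Step 9
Reactants: 13 (2R,3R)-3-(tert-butyldimethylsilyloxy)-2-[4-(tert-butyldimethylsilyloxy)phenyl]-5-(phenylthio)-2,3-dihydro-4H-pyran-4-one
Product: 14 (2R,3R)-3-(tert-butyldimethylsilyloxy)-2-[4-(tert-butyldimethylsilyloxy)phenyl]-5-(phenylsulfinyl)-2,3-dihydro-4H-pyran-4-one (both sulfur epimers)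
Conditions: mCPBA (1.0 equiv), NaHCO3, CH2Cl2, −78 °C
Reagents that add atoms: 3-chloroperoxybenzoic acid O=C(OO)c1cccc(Cl)c1
Why: Chemoselective sulfide-to-sulfoxide oxidation with one equivalent of peracid at low temperature, to which the electron-poor push–pull alkene and the silyl ethers are inert; the uncontrolled sulfur centre is lost in step 10.

Step 10
Reactants: 14 (2R,3R)-3-(tert-butyldimethylsilyloxy)-2-[4-(tert-butyldimethylsilyloxy)phenyl]-5-(phenylsulfinyl)-2,3-dihydro-4H-pyran-4-one; 5 (1E,3Z,6E)-1-methoxy-7,11-dimethyl-1,3-bis(trimethylsilyloxy)dodeca-1,3,6,10-tetraene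
Product: 18 (2R,3R)-3-(tert-butyldimethylsilyloxy)-2-[4-(tert-butyldimethylsilyloxy)phenyl]-8-geranyl-5,7-dihydroxychroman-4-one, via cycloadduct 15 (not isolated), via dienyl ketal 16 (not isolated), via bis-trimethylsilyl ether 17 (not isolated)
Conditions: 5 (3 equiv), toluene, 80 °C, sealed tube; then 0.5 M aq. citric acid, THF, 23 °C
Reagents that add atoms: none
Why: Proposed new method: the geranyl-bearing C4 terminus of diene 5, its most nucleophilic carbon, should bond to the electrophilic β-carbon C8a of sulfinyl enone 14 while the ketene acetal carbon bonds to the sulfinyl-bearing C4a, in an asynchronous normal-demand Diels–Alder reaction that closes ring A as a six-membered carbocycle by (4+2) cycloaddition to give 15. Suprafacial addition places the sulfinyl group on C4a cis to H8a, so thermal sulfoxide syn-elimination at the same temperature should restore C4a=C8a (16), 1,4-loss of methanol then aromatises the ring (17), and mild aqueous acid frees the C5 and C7 phenols. The closest known reaction type is the Diels–Alder/aromatisation of 1,1,3-trioxygenated dienes with halo- or sulfinylquinones and with 3-substituted chromones; a 2,3-dihydropyran-4-one has not served as the two-carbon partner. No lasting stereocentre is formed, since the centres created at C4a, C5, C8 and C8a are erased on aromatisation and C2 and C3 are not touched under neutral thermal conditions. The selectivity needed is regiochemical (geranyl carbon bonded to C8a, not C4a) and is secured by the push–pull polarisation of the alkene, whose only electrophilic carbon is C8a, matched with the C4-nucleophilic diene.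

Step 11
Reactants: 18 (2R,3R)-3-(tert-butyldimethylsilyloxy)-2-[4-(tert-butyldimethylsilyloxy)phenyl]-8-geranyl-5,7-dihydroxychroman-4-one
Product: 19 (2R,3R)-8-geranyl-3,5,7-trihydroxy-2-(4-hydroxyphenyl)chroman-4-one
Conditions: HF·pyridine, pyridine, THF, 0 → 23 °C
Reagents that add atoms: none
Why: Fluoride cleavage of the aryl and the secondary alkyl silyl ether under buffered, weakly acidic conditions, which avoid both phenoxide-triggered opening of ring C (C2 epimerisation) and acid-induced cyclisation of the geranyl chain onto the C7 phenol.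

**Compound list**

1 | methyl acetoacetate | CC(=O)CC(=O)OC | starting material
2 | geranyl bromide, (2E)-1-bromo-3,7-dimethylocta-2,6-diene | CC(C)=CCC/C(C)=C/CBr | starting material
3 | methyl (6E)-7,11-dimethyl-3-oxododeca-6,10-dienoate | COC(=O)CC(=O)CC/C=C(\C)CCC=C(C)C | intermediate
4 | methyl (2Z,6E)-7,11-dimethyl-3-(trimethylsilyloxy)dodeca-2,6,10-trienoate | COC(=O)/C=C(\O[Si](C)(C)C)CC/C=C(\C)CCC=C(C)C | intermediate
5 | (1E,3Z,6E)-1-methoxy-7,11-dimethyl-1,3-bis(trimethylsilyloxy)dodeca-1,3,6,10-tetraene | CO/C(O[Si](C)(C)C)=C\C(O[Si](C)(C)C)=C\C/C=C(\C)CCC=C(C)C | intermediate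
6 | 4-hydroxybenzaldehyde | O=Cc1ccc(O)cc1 | starting material
7 | 4-(tert-butyldimethylsilyloxy)benzaldehyde | O=Cc1ccc(O[Si](C)(C)C(C)(C)C)cc1 | intermediate
8 | (E)-1-methoxy-3-(trimethylsilyloxy)buta-1,3-diene | CO/C=C/C(=C)O[Si](C)(C)C | starting material
9 | (1E,5S)-5-[4-(tert-butyldimethylsilyloxy)phenyl]-1-methoxy-5-(trimethylsilyloxy)pent-1-en-3-one | CO/C=C/C(=O)C[C@H](O[Si](C)(C)C)c1ccc(O[Si](C)(C)C(C)(C)C)cc1 | intermediate (not isolated)
10 | (2S)-2-[4-(tert-butyldimethylsilyloxy)phenyl]-2,3-dihydro-4H-pyran-4-one | C1=CO[C@H](c2ccc(O[Si](C)(C)C(C)(C)C)cc2)CC1=O | intermediate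
11 | (2R,3R)-2-[4-(tert-butyldimethylsilyloxy)phenyl]-3-hydroxy-2,3-dihydro-4H-pyran-4-one (2,3-trans) | C1=CO[C@H](c2ccc(O[Si](C)(C)C(C)(C)C)cc2)[C@@H](O)C1=O | intermediate
12 | (2R,3R)-3-(tert-butyldimethylsilyloxy)-2-[4-(tert-butyldimethylsilyloxy)phenyl]-2,3-dihydro-4H-pyran-4-one | C1=CO[C@H](c2ccc(O[Si](C)(C)C(C)(C)C)cc2)[C@@H](O[Si](C)(C)C(C)(C)C)C1=O | intermediate
13 | (2R,3R)-3-(tert-butyldimethylsilyloxy)-2-[4-(tert-butyldimethylsilyloxy)phenyl]-5-(phenylthio)-2,3-dihydro-4H-pyran-4-one | c1ccccc1SC2=CO[C@H](c3ccc(O[Si](C)(C)C(C)(C)C)cc3)[C@@H](O[Si](C)(C)C(C)(C)C)C2=O | intermediate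
14 | (2R,3R)-3-(tert-butyldimethylsilyloxy)-2-[4-(tert-butyldimethylsilyloxy)phenyl]-5-(phenylsulfinyl)-2,3-dihydro-4H-pyran-4-one, mixture of sulfur epimers | O=S(c1ccccc1)C2=CO[C@H](c3ccc(O[Si](C)(C)C(C)(C)C)cc3)[C@@H](O[Si](C)(C)C(C)(C)C)C2=O | intermediate
15 | cis-fused cycloadduct: (2R,3R)-3-(tert-butyldimethylsilyloxy)-2-[4-(tert-butyldimethylsilyloxy)phenyl]-8-geranyl-5-methoxy-4a-(phenylsulfinyl)-5,7-bis(trimethylsilyloxy)-4a,5,8,8a-tetrahydrochroman-4-one, mixture at C4a, C5, C8, C8a and sulfur | CC(C)=CCC/C(C)=C/CC1C(O[Si](C)(C)C)=CC(OC)(O[Si](C)(C)C)C2(S(=O)c3ccccc3)C1O[C@H](c4ccc(O[Si](C)(C)C(C)(C)C)cc4)[C@@H](O[Si](C)(C)C(C)(C)C)C2=O | intermediate (not isolated)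
16 | (2R,3R)-3-(tert-butyldimethylsilyloxy)-2-[4-(tert-butyldimethylsilyloxy)phenyl]-8-geranyl-5-methoxy-5,7-bis(trimethylsilyloxy)-5,8-dihydrochroman-4-one, mixture at C5 and C8 | CC(C)=CCC/C(C)=C/CC1C(O[Si](C)(C)C)=CC(OC)(O[Si](C)(C)C)C2=C1O[C@H](c3ccc(O[Si](C)(C)C(C)(C)C)cc3)[C@@H](O[Si](C)(C)C(C)(C)C)C2=O | intermediate (not isolated)
17 | (2R,3R)-3-(tert-butyldimethylsilyloxy)-2-[4-(tert-butyldimethylsilyloxy)phenyl]-8-geranyl-5,7-bis(trimethylsilyloxy)chroman-4-one | CC(C)=CCC/C(C)=C/Cc1c(O[Si](C)(C)C)cc(O[Si](C)(C)C)c2c1O[C@H](c3ccc(O[Si](C)(C)C(C)(C)C)cc3)[C@@H](O[Si](C)(C)C(C)(C)C)C2=O | intermediate (not isolated)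
18 | (2R,3R)-3-(tert-butyldimethylsilyloxy)-2-[4-(tert-butyldimethylsilyloxy)phenyl]-8-geranyl-5,7-dihydroxychroman-4-one | CC(C)=CCC/C(C)=C/Cc1c(O)cc(O)c2c1O[C@H](c3ccc(O[Si](C)(C)C(C)(C)C)cc3)[C@@H](O[Si](C)(C)C(C)(C)C)C2=O | intermediate
19 | (2R,3R)-8-[(2E)-3,7-dimethylocta-2,6-dien-1-yl]-3,5,7-trihydroxy-2-(4-hydroxyphenyl)chroman-4-one | CC(C)=CCC/C(C)=C/Cc1c(O)cc(O)c2c1O[C@H](c1ccc(O)cc1)[C@@H](O)C2=O | target

**Step count and risks**

Total steps: 11. Longest linear sequence: 8 steps (steps 4 to 11, from 4-hydroxybenzaldehyde); the diene arm contributes steps 1 to 3.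

Steps most likely to fail:

1. Step 10 (ring A annulation).
   - What may go wrong: the cycloaddition may be slower than thermal decay of the silyl ketene acetal; the diene may transfer silicon to the sulfoxide oxygen and start a Pummerer-type consumption of both partners; or aromatisation may stall before methanol is lost.
   - Fallback (known reactions only; ring C is built onto a preformed ring A), setting out from geranyl bromide 2 and returning at target 19:
     - C-alkylation of commercial 2,4,6-trihydroxyacetophenone with 2 (DBU, THF) gives 3-geranyl-2,4,6-trihydroxyacetophenone F1; the two free ring positions are equivalent.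
     - Two equivalents of MOMCl with iPr2NEt cap the 4- and 6-hydroxyls and leave free the hindered, chelated hydroxyl beside the geranyl group, giving the bis-MOM ether F2; this fixes the 8-geranyl pattern.
     - Me2NCH(OMe)2 in toluene gives the enaminone F3, which closes on brief exposure to aqueous acetic acid to 8-geranyl-5,7-bis(methoxymethoxy)chromone F4.
     - Enantioselective conjugate addition of 4-(methoxymethoxy)phenylboronic acid (Pd(OCOCF3)2, the t-BuPyOx enantiomer that leads to 2S, NH4PF6, ClCH2CH2Cl/H2O, 40 °C) gives the (2S)-flavanone F5.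
     - Deprotonation with LiN(SiMe3)2 at −78 °C and oxidation with 2-(phenylsulfonyl)-3-phenyloxaziridine, anti to the C2 aryl group, gives the trans-3-hydroxyflavanone F6.
     - HCl in methanol at 23 °C removes the three MOM groups and returns to the route at target 19, so step 11 is not needed.

2. Step 6 (C3 hydroxylation).
   - What may go wrong: β-elimination of O1 from the C3 enolate (ring opening and loss of the C2 centre), or oxygen transfer syn to the aryl group.
   - Fallback, setting out from 10: Mn(OAc)3·2H2O (trivalent manganese) in benzene at reflux should acetoxylate C3 trans to the aryl group without a free enolate, giving the trans-3-acetoxypyranone F7. K2CO3 in methanol at 0 °C then cleaves the acetate and returns to the route at 11.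

3. Step 8 (C5 sulfenylation).
   - What may go wrong: the sulfenyl chloride may add across C5=C6 without re-elimination, or attack the electron-rich silyloxyarene.
   - Fallback, setting out from 12: N-bromosuccinimide in CH2Cl2 at 0 °C gives the 5-bromopyranone F8. C–S cross-coupling with thiophenol (Pd2(dba)3 as the zerovalent palladium source, Xantphos, iPr2NEt, dioxane, 90 °C) returns to the route at 13.

**Further compounds**

F1 | step 10 | 1-[3-geranyl-2,4,6-trihydroxyphenyl]ethanone | CC(=O)c1c(O)cc(O)c(C/C=C(\C)CCC=C(C)C)c1O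
F2 | step 10 | 1-[3-geranyl-2-hydroxy-4,6-bis(methoxymethoxy)phenyl]ethanone | CC(=O)c1c(OCOC)cc(OCOC)c(C/C=C(\C)CCC=C(C)C)c1O
F3 | step 10 | (E)-3-(dimethylamino)-1-[3-geranyl-2-hydroxy-4,6-bis(methoxymethoxy)phenyl]prop-2-en-1-one | CN(C)/C=C/C(=O)c1c(OCOC)cc(OCOC)c(C/C=C(\C)CCC=C(C)C)c1O
F4 | step 10 | 8-geranyl-5,7-bis(methoxymethoxy)-4H-chromen-4-one | O=c1ccoc2c(C/C=C(\C)CCC=C(C)C)c(OCOC)cc(OCOC)c12
F5 | step 10 | (2S)-8-geranyl-5,7-bis(methoxymethoxy)-2-[4-(methoxymethoxy)phenyl]chroman-4-one | CC(C)=CCC/C(C)=C/Cc1c(OCOC)cc(OCOC)c2c1O[C@H](c3ccc(OCOC)cc3)CC2=O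
F6 | step 10 | (2R,3R)-8-geranyl-3-hydroxy-5,7-bis(methoxymethoxy)-2-[4-(methoxymethoxy)phenyl]chroman-4-one | CC(C)=CCC/C(C)=C/Cc1c(OCOC)cc(OCOC)c2c1O[C@H](c3ccc(OCOC)cc3)[C@@H](O)C2=O
F7 | step 6 | (2R,3R)-3-acetoxy-2-[4-(tert-butyldimethylsilyloxy)phenyl]-2,3-dihydro-4H-pyran-4-one | C1=CO[C@H](c2ccc(O[Si](C)(C)C(C)(C)C)cc2)[C@@H](OC(C)=O)C1=O
F8 | step 8 | (2R,3R)-5-bromo-3-(tert-butyldimethylsilyloxy)-2-[4-(tert-butyldimethylsilyloxy)phenyl]-2,3-dihydro-4H-pyran-4-one | BrC1=CO[C@H](c2ccc(O[Si](C)(C)C(C)(C)C)cc2)[C@@H](O[Si](C)(C)C(C)(C)C)C1=O
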